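## Analysis of the target

The target is a flavonol: a 4H‑chromen‑4‑one (rings A and C) with a hydroxyl at C3 and a 3,4‑dihydroxyphenyl ring B on C2. Ring A is substituted at every position except C6 (5‑OH, 7‑OMe, 8‑OAc). There is no stereocentre, so the problem is one of connectivity and of telling six oxygen atoms apart. The sensitive groups are the aryl acetate on O8 (lost to base, fluoride or alcoholysis), the free catechol of ring B, and the 5,8‑dioxygenated ring A, which is easily oxidised to the 5,8‑quinone. The difficulty is that the acetate must sit on O8 alone while four other hydroxyls are free, and the methyl on O7 alone, so the last steps must be neutral and O5 must be distinguished from O8. Two relations in ring A help: O5 and O8 are para to each other (a hydroquinone pair reachable from a quinone), and the 5‑OH is hydrogen‑bonded to the C4 carbonyl, which makes it far less nucleophilic than the 8‑OH. The strategy rests on ring B: C3' and C4' carry adjacent oxygens and C1' is bonded to C2 of ring C, so C2'–C3'–C4'–C5' with both oxygens corresponds to a 2,3‑dioxygenated butadiene and C1'–C6' to an alkyne on C2.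

## Retrosynthetic reasoning

**21 from 20.** The last operation removes three benzyl groups from O3, O3' and O4' by hydrogenolysis. This is the one deprotection that is neutral and non‑nucleophilic, so the O8 acetate survives. Every hydroxyl that is free in 21, except the chelated 5‑OH, is therefore carried as a benzyl ether.

**20 from 19.** The acyl–O8 bond is cut. In 19 only two hydroxyls are free, the chelated 5‑OH and the unchelated 8‑OH, so a kinetic acylation should place the acetyl group on O8.

**19 from 17 through 18.** The two O–CH3 bonds at O5 and O8 are cut by way of the para‑quinone 18: oxidative demethylation with a tetravalent cerium oxidant, then a mild two‑electron reduction. Only O5 and O8 are para‑related, so the O7 methyl ether stays. This lets ring A travel through all carbon–carbon bond formations as three robust methyl ethers.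

**17 from 16.** The silyl groups on O3' and O4' are exchanged for benzyl groups. Silyl aryl ethers would not survive the oxidation, and their removal at the end would need a fluoride source that endangers the acetate.

**16 from 13 and 14 (key disconnection).** Ring B is taken apart: removal of aromaticity leads back to the 1,4‑cyclohexadiene 15, and a retro‑[4+2] cuts C1'–C2' and C5'–C6' to give the alkyne 13 and the diene 14. The cut is made here because the two oxygens of ring B sit on adjacent carbons that map onto the symmetrical diene, so no regiochemical question arises, and both arrive already differentiated from the other oxygens. The forward reaction must make the alkyne of 13 the only reacting π‑bond and must aromatise 15 without harming the O3 benzyl ether.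

**13 from 10 and 11 through 12.** The C2–C(sp) bond is cut; a palladium/copper coupling joins the vinyl iodide 10 to the silyl‑capped alkyne 11, and the silyl cap is then removed. The cap prevents double coupling and homocoupling.

**10 from 8 through 9.** The C2–I bond is cut. C2–H is the most acidic C–H of 8, so a hindered zinc amide gives 9, which is quenched with an electrophilic iodine source.

**8 from 5 through 6 and 7.** The O3–benzyl bond and then the C3–O bond are cut. The oxygen is introduced by epoxidation of C2=C3 to 6 and acid isomerisation to 7, which avoids an α‑oxygenated ketone precursor.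

**5 from 3 through 4.** O1–C2 and C2–C3 are cut. C2 comes from a formamide acetal that condenses with the methyl ketone of 3 to the enaminone 4, which closes on the phenol.

**3 from 1 through 2.** The C4–C4a bond is cut (Friedel–Crafts acylation of 1), and the methyl group is removed from the oxygen that becomes O1. In 2 this is the methoxy group crowded between the acetyl group and a second methoxy group, so acylation and demethylation can be run in one flask with the same Lewis acid.

## Alternatives that were turned down

**Alternative 1: carbene‑catalysed crossed benzoin forming C3–C4.**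
- Disconnection: C3–C4 of a dihydroflavonol.
- Forward key step: a triazolium‑derived carbene converts the ring A aldehyde of dialdehyde A2 into an acyl‑anion equivalent that adds to the side‑chain aldehyde and closes ring C as the racemic trans‑dihydroflavonol A1.
- For it: the C3 oxygen and the C4 carbonyl are set in one mild, metal‑free, redox‑neutral step, and ring B arrives intact. On this point it is stronger than the chosen route, which needs an epoxidation, a benzylation, a zincation and a coupling to functionalise C2 and C3.
- Against it:
  - The carbene must attack the aromatic aldehyde of A2, which lies between two ortho oxygen substituents and is deactivated by three donors. The aliphatic α‑aryl‑α‑aryloxy aldehyde is more electrophilic and less hindered, so the Breslow intermediate is expected on the wrong carbon, giving the regioisomeric acyloin or homo‑coupling.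
  - A2 is a readily enolised aldehyde that is awkward to make and store.
  - The two stereocentres of A1 are destroyed in the extra dehydrogenation to the flavonol, so the diastereocontrol buys nothing.
  - The ring A endgame from 17 onward would still be needed.
- Comparison: the chosen strategy offers a key precursor, 13, with only one π‑bond that can react, so the selectivity question of A2 does not arise.

**Alternative 2: Friedel–Crafts closure of an aryloxycinnamic acid forming C4–C4a.**
- Disconnection: C4–C4a.
- Forward key step: the (Z)‑acid A4 is activated by an acid anhydride or a strongly acidic dehydrating medium, and the acylium carbon attacks the phenoxy ring to give flavone A3.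
- For it: it is short and convergent. The closure is regiochemically unambiguous, since only one position ortho to the ether oxygen is free, and that position is activated by two methoxy groups. As a ring‑forming step it is more dependable than an untried cycloaddition, and here it is stronger than the chosen route.
- Against it:
  - A3 has no oxygen at C3. Late C3 hydroxylation of a flavone with two electron‑rich rings and a later benzylation would be needed.
  - The strongly acidic medium threatens the benzyl ethers, by cleavage or benzyl transfer to ring A.
  - Only the Z isomer can close. The E isomer places the acylium next to the electron‑rich ring B and can give an indenone.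
- Comparison: the chosen strategy carries the C3 oxygen from an early stage, and builds ring B under neutral conditions.

**Alternative 3: Moore benzannulation building ring A on a pyranone.**
- Disconnection: ring A (C4a–C5 in the electrocyclisation, C8–C8a in the preceding carbonyl addition).
- Forward key step: heating cyclobutenone A6 opens it to a dienylketene that closes by 6π electrocyclisation and tautomerises to A5.
- For it: A5 is identical with 19. Ring A is delivered at the hydroquinone oxidation level with the O7 methyl in place, so the cerium oxidation and the reduction are not needed. On this point it is clearly stronger. The pericyclic cascade itself is reliable.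
- Against it:
  - A6 requires a 2‑aryl‑3‑benzyloxy‑4‑pyranone metalated next to the ring oxygen as a hard nucleophile. Such pyranones are prone to ring opening.
  - The nucleophile must add to one carbonyl of an unsymmetrical, base‑sensitive cyclobutenedione that is not a commodity.
  - The pyranone carrying ring B needs several steps of its own, so the aryl–C2 problem is moved, not solved.
  - The hydroquinone is formed hot and is air‑sensitive.
- Comparison: the chosen strategy starts from arene 1, which already holds all four ring A oxygens. It reaches 19 by a para‑dimethoxy to quinone to hydroquinone sequence with close precedent. The risk sits in one step that has an independent fallback.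

Key step: step 8

Remark on the chemistry: in step 1 the methyl ether cleaved by AlCl3 is taken to be the one flanked by the acetyl group and a second methoxy group; 1, 11 and 14 are bought.

## Route

Step 1
Reactants: 1 1,2,3,5-tetramethoxybenzene
Product: 3 1-(2-hydroxy-3,4,6-trimethoxyphenyl)ethanone, via 1-(2,3,4,6-tetramethoxyphenyl)ethanone 2 (not isolated)
Conditions: AcCl, AlCl3 (2.5 equiv), CH2Cl2, 0 °C → rt; aq. HCl work-up
Reagents that add atoms: acetyl chloride CC(Cl)=O
Why: Friedel–Crafts acylation occurs at one of the two equivalent free positions of 1; excess AlCl3 then cleaves, through a six-membered aluminium chelate with the ketone, the ortho methyl ether that is twisted out of plane between the acetyl group and a second methoxy group, which is the oxygen needed as O1.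

Step 2
Reactants: 3 1-(2-hydroxy-3,4,6-trimethoxyphenyl)ethanone
Product: 5 5,7,8-trimethoxy-4H-chromen-4-one, via enaminone 4 (not isolated)
Conditions: Me2NCH(OMe)2, toluene, 100 °C; evaporate; then conc. HCl, CH2Cl2, 40 °C
Reagents that add atoms: N,N-dimethylformamide dimethyl acetal COC(OC)N(C)C
Why: Condensation of the methyl ketone with the amide acetal gives the vinylogous amide 4; acid then triggers intramolecular oxa-Michael addition of the phenol (6-endo-trig) and loss of dimethylamine, the standard enaminone route to 2,3-unsubstituted chromones.

Step 3
Reactants: 5 5,7,8-trimethoxy-4H-chromen-4-one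
Product: 7 3-hydroxy-5,7,8-trimethoxy-4H-chromen-4-one, via 2,3-epoxychromanone 6 (not isolated)
Conditions: 30% H2O2, aq. NaOH (cat.), CH2Cl2/MeOH, 0 °C; then conc. HCl, EtOH, 60 °C
Reagents that add atoms: hydrogen peroxide OO
Why: Weitz–Scheffer nucleophilic epoxidation of the enone C2=C3 gives the cis-fused racemic epoxide 6; acid opens it at C2 to an oxocarbenium ion stabilised by O1 and loss of H3 re-forms the pyranone, a net isomerisation to the 3-hydroxychromone that is established for chromones.

Step 4
Reactants: 7 3-hydroxy-5,7,8-trimethoxy-4H-chromen-4-one
Product: 8 3-(benzyloxy)-5,7,8-trimethoxy-4H-chromen-4-one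
Conditions: BnBr, K2CO3, DMF, 50 °C
Reagents that add atoms: benzyl bromide BrCc1ccccc1
Why: Williamson etherification of the acidic enolic 3-OH; the benzyl group masks O3 until the last step and also acidifies C2–H for the next step.

Step 5
Reactants: 8 3-(benzyloxy)-5,7,8-trimethoxy-4H-chromen-4-one
Product: 10 3-(benzyloxy)-2-iodo-5,7,8-trimethoxy-4H-chromen-4-one, via chromen-2-ylzinc chloride 9 (not isolated)
Conditions: (TMP)ZnCl·LiCl (TMP = 2,2,6,6-tetramethylpiperidide, 1.3 equiv), THF, 25 °C; then I2, 0 °C
Reagents that add atoms: iodine II
Why: Directed zincation with a hindered amide base: C2–H is the most acidic C–H (sp2, next to O1, β to the carbonyl, ortho to the benzyloxy group) and the covalent C–Zn bond of 9 does not attack the carbonyl; iodinolysis then gives the β-iodoenone 10.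

Step 6
Reactants: 10 3-(benzyloxy)-2-iodo-5,7,8-trimethoxy-4H-chromen-4-one; 11 trimethylsilylacetylene
Product: 12 3-(benzyloxy)-5,7,8-trimethoxy-2-[(trimethylsilyl)ethynyl]-4H-chromen-4-one
Conditions: PdCl2(PPh3)2 (cat.), CuI (cat.), Et3N, THF, rt
Reagents that add atoms: none
Why: Sonogashira coupling; oxidative addition of the electron-poor C2–I bond to zerovalent palladium is fast at room temperature and the tertiary amine cannot add irreversibly at C2.

Step 7
Reactants: 12 3-(benzyloxy)-5,7,8-trimethoxy-2-[(trimethylsilyl)ethynyl]-4H-chromen-4-one
Product: 13 3-(benzyloxy)-2-ethynyl-5,7,8-trimethoxy-4H-chromen-4-one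
Conditions: Bu4NF, AcOH (1:1), THF, −20 → 0 °C
Reagents that add atoms: none
Why: Fluoride-induced protodesilylation of the C(sp)–Si bond; buffering with acetic acid keeps the medium free of alkoxide or unbuffered fluoride that could add in conjugate fashion to the activated terminal alkyne.

Step 8
Reactants: 13 3-(benzyloxy)-2-ethynyl-5,7,8-trimethoxy-4H-chromen-4-one; 14 2,3-bis(trimethylsilyloxy)-1,3-butadiene
Product: 16 3-(benzyloxy)-2-[3,4-bis(trimethylsilyloxy)phenyl]-5,7,8-trimethoxy-4H-chromen-4-one, via cyclohexa-1,4-diene cycloadduct 15 (not isolated)
Conditions: 14 (3 equiv), 2,6-di-tert-butyl-4-methylphenol (cat.), toluene, 120 °C, sealed tube; excess 14 removed in vacuo; then DDQ (1.1 equiv), toluene, 0 °C → rt; filtered and used crude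
Reagents that add atoms: none
Why: A normal-electron-demand Diels–Alder reaction joins the HOMO of 14, raised by two silyloxy donors, to the LUMO of the alkyne of 13, which is lowered by conjugation through C2=C3 to the C4 carbonyl (a vinylogous ynone). Ring B closes as a six-membered carbocycle by intermolecular [4+2] annulation in which C1'–C2' and C5'–C6' form suprafacially on both partners in one transition state, giving the 1,4-cyclohexadiene 15. DDQ then abstracts hydride from a doubly allylic CH2 of 15 (the cation is stabilised by the neighbouring silyl enol ether) and loss of a proton gives the arene 16, with aromatisation as the driving force. The closest known reaction type is the thermal cycloaddition of 2,3-bis(silyloxy)butadienes to acetylenic esters and ketones followed by dehydrogenation to catechol bis(silyl ethers). No stereocentre is formed; 15 and 16 are achiral. The step needs chemoselectivity only: the C2=C3 bond of ring C is tetrasubstituted, donor-substituted and part of the pyranone, so it is no dienophile, and the C2 symmetry of 14 gives a single regioisomer whatever the orientation. Dehydrogenation of 15 is much faster than oxidation of the benzyl ether, and partial loss of a silyl group is harmless because step 9 removes both. If the thermal rate is too low, the same bonds would be formed at room temperature in CH2Cl2 with the reduced cobalt species generated from CoBr2(dppe), Zn and ZnI2, which couples diene and alkyne through a cobaltacycle.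

Step 9
Reactants: 16 3-(benzyloxy)-2-[3,4-bis(trimethylsilyloxy)phenyl]-5,7,8-trimethoxy-4H-chromen-4-one
Product: 17 3-(benzyloxy)-2-[3,4-bis(benzyloxy)phenyl]-5,7,8-trimethoxy-4H-chromen-4-one
Conditions: KF (5 equiv), BnBr (2.5 equiv), DMF, rt → 50 °C, Ar
Reagents that add atoms: benzyl bromide BrCc1ccccc1
Why: Fluoride cleaves both ArO–Si bonds and the phenoxides are benzylated at once (Williamson etherification), which avoids handling the free, air-sensitive catechol and gives ethers that survive oxidation and acetylation.

Step 10
Reactants: 17 3-(benzyloxy)-2-[3,4-bis(benzyloxy)phenyl]-5,7,8-trimethoxy-4H-chromen-4-one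
Product: 18 3-(benzyloxy)-2-[3,4-bis(benzyloxy)phenyl]-7-methoxy-4H-chromene-4,5,8-trione
Conditions: (NH4)2Ce(NO3)6 (2.5 equiv), MeCN/H2O, 0 °C
Reagents that add atoms: water O
Why: Oxidative demethylation of a para-dimethoxyarene by tetravalent cerium (two one-electron oxidations, addition of water at C5 and C8, loss of two methanol); only O5 and O8 are para to each other, so O7 keeps its methyl, and the same conversion of 5,7,8-trimethoxyflavones into 7-methoxy-5,8-quinones is long established with nitric acid as oxidant.

Step 11
Reactants: 18 3-(benzyloxy)-2-[3,4-bis(benzyloxy)phenyl]-7-methoxy-4H-chromene-4,5,8-trione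
Product: 19 3-(benzyloxy)-2-[3,4-bis(benzyloxy)phenyl]-5,8-dihydroxy-7-methoxy-4H-chromen-4-one
Conditions: Na2S2O4, EtOAc/H2O, rt, Ar
Reagents that add atoms: none
Why: Two-electron reduction of the quinone to the hydroquinone by dithionite; the conditions are neutral and do not affect benzyl ethers or the pyranone.

Step 12
Reactants: 19 3-(benzyloxy)-2-[3,4-bis(benzyloxy)phenyl]-5,8-dihydroxy-7-methoxy-4H-chromen-4-one
Product: 20 3-(benzyloxy)-2-[3,4-bis(benzyloxy)phenyl]-5-hydroxy-7-methoxy-4-oxo-4H-chromen-8-yl acetate
Conditions: Ac2O (1.1 equiv), pyridine, CH2Cl2, 0 °C, Ar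
Reagents that add atoms: acetic anhydride CC(=O)OC(C)=O
Why: Kinetically selective O-acylation: the 5-OH is held in a strong hydrogen bond to the C4 carbonyl and is a poor nucleophile, so one equivalent of anhydride without an acyl-transfer catalyst should acylate the free 8-OH only.

Step 13
Reactants: 20 3-(benzyloxy)-2-[3,4-bis(benzyloxy)phenyl]-5-hydroxy-7-methoxy-4-oxo-4H-chromen-8-yl acetate
Product: 21 gossypetin 7-methyl ether 8-acetate
Conditions: H2 (1 atm), 10% Pd/C, EtOAc/THF, rt
Reagents that add atoms: none
Why: Hydrogenolysis of the three benzyl ethers on palladium; the neutral, aprotic medium leaves the aryl acetate in place and the C2=C3 bond of a flavonol is not hydrogenated under these conditions.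

## Compound list

1 | 1,2,3,5-tetramethoxybenzene | COc1cc(OC)c(OC)c(OC)c1 | starting material
2 | 1-(2,3,4,6-tetramethoxyphenyl)ethanone (formed in the flask) | CC(=O)c1c(OC)cc(OC)c(OC)c1OC | intermediate
3 | 1-(2-hydroxy-3,4,6-trimethoxyphenyl)ethanone | CC(=O)c1c(OC)cc(OC)c(OC)c1O | intermediate
4 | (E)-3-(dimethylamino)-1-(2-hydroxy-3,4,6-trimethoxyphenyl)prop-2-en-1-one (enaminone, formed in the flask) | CN(C)/C=C/C(=O)c1c(OC)cc(OC)c(OC)c1O | intermediate
5 | 5,7,8-trimethoxy-4H-chromen-4-one | COc1cc(OC)c2c(=O)ccoc2c1OC | intermediate
6 | racemic cis-fused 2,3-epoxy-5,7,8-trimethoxychroman-4-one (one enantiomer drawn, formed in the flask) | COc1cc(OC)c2C(=O)[C@H]3O[C@H]3Oc2c1OC | intermediate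
7 | 3-hydroxy-5,7,8-trimethoxy-4H-chromen-4-one | COc1cc(OC)c2c(=O)c(O)coc2c1OC | intermediate
8 | 3-(benzyloxy)-5,7,8-trimethoxy-4H-chromen-4-one | COc1cc(OC)c2c(=O)c(OCc3ccccc3)coc2c1OC | intermediate
9 | [3-(benzyloxy)-5,7,8-trimethoxy-4-oxo-4H-chromen-2-yl]zinc chloride, LiCl complex (formed in the flask) | COc1cc(OC)c2c(=O)c(OCc3ccccc3)c([Zn]Cl)oc2c1OC | intermediate
10 | 3-(benzyloxy)-2-iodo-5,7,8-trimethoxy-4H-chromen-4-one | COc1cc(OC)c2c(=O)c(OCc3ccccc3)c(I)oc2c1OC | intermediate
11 | trimethylsilylacetylene | C#C[Si](C)(C)C | starting material
12 | 3-(benzyloxy)-5,7,8-trimethoxy-2-[(trimethylsilyl)ethynyl]-4H-chromen-4-one | COc1cc(OC)c2c(=O)c(OCc3ccccc3)c(C#C[Si](C)(C)C)oc2c1OC | intermediate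
13 | 3-(benzyloxy)-2-ethynyl-5,7,8-trimethoxy-4H-chromen-4-one | C#Cc1oc2c(OC)c(OC)cc(OC)c2c(=O)c1OCc1ccccc1 | intermediate
14 | 2,3-bis(trimethylsilyloxy)-1,3-butadiene | C=C(O[Si](C)(C)C)C(=C)O[Si](C)(C)C | starting material
15 | 3-(benzyloxy)-2-[4,5-bis(trimethylsilyloxy)cyclohexa-1,4-dien-1-yl]-5,7,8-trimethoxy-4H-chromen-4-one (cycloadduct, formed in the flask) | COc1cc(OC)c2c(=O)c(OCc3ccccc3)c(C3=CCC(O[Si](C)(C)C)=C(O[Si](C)(C)C)C3)oc2c1OC | intermediate
16 | 3-(benzyloxy)-2-[3,4-bis(trimethylsilyloxy)phenyl]-5,7,8-trimethoxy-4H-chromen-4-one | COc1cc(OC)c2c(=O)c(OCc3ccccc3)c(-c3ccc(O[Si](C)(C)C)c(O[Si](C)(C)C)c3)oc2c1OC | intermediate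
17 | 3-(benzyloxy)-2-[3,4-bis(benzyloxy)phenyl]-5,7,8-trimethoxy-4H-chromen-4-one | COc1cc(OC)c2c(=O)c(OCc3ccccc3)c(-c3ccc(OCc4ccccc4)c(OCc4ccccc4)c3)oc2c1OC | intermediate
18 | 3-(benzyloxy)-2-[3,4-bis(benzyloxy)phenyl]-7-methoxy-4H-chromene-4,5,8-trione | COC1=CC(=O)C2=C(OC(-c3ccc(OCc4ccccc4)c(OCc4ccccc4)c3)=C(OCc3ccccc3)C2=O)C1=O | intermediate
19 | 3-(benzyloxy)-2-[3,4-bis(benzyloxy)phenyl]-5,8-dihydroxy-7-methoxy-4H-chromen-4-one | COc1cc(O)c2c(=O)c(OCc3ccccc3)c(-c3ccc(OCc4ccccc4)c(OCc4ccccc4)c3)oc2c1O | intermediate
20 | 3-(benzyloxy)-2-[3,4-bis(benzyloxy)phenyl]-5-hydroxy-7-methoxy-4-oxo-4H-chromen-8-yl acetate | COc1cc(O)c2c(=O)c(OCc3ccccc3)c(-c3ccc(OCc4ccccc4)c(OCc4ccccc4)c3)oc2c1OC(C)=O | intermediate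
21 | gossypetin 7-methyl ether 8-acetate, 2-(3,4-dihydroxyphenyl)-3,5-dihydroxy-7-methoxy-4-oxo-4H-chromen-8-yl acetate | COc1cc(O)c2c(=O)c(O)c(-c3ccc(O)c(O)c3)oc2c1OC(C)=O | target

## Step count and least certain steps

Total step count: 13. Longest linear sequence: 13 steps (1 to 21); 11 and 14 are bought and enter in steps 6 and 8.

**Step 8 (key step).** The cycloaddition may be too slow at temperatures that both partners tolerate, so that thermal oligomerisation of the enynone and decomposition of the silyloxydiene win. Open-chain conjugate addition of the silyl enol ether to the activated alkyne without ring closure is also possible. The first response stays inside the step: the cobalt-catalysed cycloaddition named above. The fallback that changes the approach sets out from iodide 10 and comes back to the route at 17. It is a Suzuki–Miyaura coupling of 10 with commercial [3,4-bis(benzyloxy)phenyl]boronic acid (Pd(PPh3)4, K2CO3, dioxane/H2O, 80 °C), which attaches ring B ready-made and makes steps 6 to 9 unnecessary. No compound outside the list is made (entry F0).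

**Step 3.** Hydroxide or hydroperoxide may open the pyranone at C2 (cleavage back toward 3) faster than the epoxide forms, because the 5- and 7-methoxy groups lower the electrophilicity of the enone. The fallback sets out from 5 and comes back at 7. Conjugate reduction of 5 with LiBH(s-Bu)3 in THF at −78 °C should give 5,7,8-trimethoxychroman-4-one F1. Nitrosation at C3 with isopentyl nitrite and HCl in EtOH gives 3-(hydroxyimino)-5,7,8-trimethoxychroman-4-one F2. Heating F2 in aqueous acid hydrolyses the oxime to the 3,4-dione, whose enol is 7. This is the classical nitrosation route from chromanones to 3-hydroxychromones.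

**Step 5.** Metalation may be diverted to C6–H, which lies between two methoxy groups, or may stay incomplete. The iodide may also be lost from 10 by addition–elimination with nucleophiles during isolation, since it is a vinylogous acyl iodide. The fallback sets out from 8 and comes back at 12, avoiding both the organozinc and the iodide. Compound 8 is activated with a silyl triflate as the 4-silyloxybenzopyrylium ion, and the copper acetylide of 11 (CuI cat., i-Pr2NEt, CH2Cl2) adds at C2. Mild acidic work-up gives 3-(benzyloxy)-5,7,8-trimethoxy-2-[(trimethylsilyl)ethynyl]chroman-4-one F3. Dehydrogenation of F3 with DDQ in dioxane at 80 °C, as for flavanones to flavones, restores the pyranone and gives 12.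

**Step 10.** Electron transfer from the dibenzyloxy-substituted ring B, or oxidation at a benzylic position, may compete with oxidation of ring A. The quinone may also suffer further attack of water at C7 with loss of the remaining methyl group. The fallback sets out from 17 and comes back at 18. AlCl3 in MeCN at rt should cleave only the methyl ether peri to the carbonyl, through chelation, giving 3-(benzyloxy)-2-[3,4-bis(benzyloxy)phenyl]-5-hydroxy-7,8-dimethoxy-4H-chromen-4-one F4. Oxidation of this para-methoxyphenol with PhI(OAc)2 in MeCN/H2O at 0 °C then gives 18 with loss of methanol, a two-electron oxidation that starts at the phenol and does not generate an arene radical cation.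

## Further compounds

F0 | step 8 | none | none
F1 | step 3 | 5,7,8-trimethoxychroman-4-one | COc1cc(OC)c2C(=O)CCOc2c1OC
F2 | step 3 | 3-(hydroxyimino)-5,7,8-trimethoxychroman-4-one (oxime geometry not defined) | COc1cc(OC)c2C(=O)C(=NO)COc2c1OC
F3 | step 5 | 3-(benzyloxy)-5,7,8-trimethoxy-2-[(trimethylsilyl)ethynyl]chroman-4-one (racemic, mixture of cis and trans isomers) | COc1cc(OC)c2C(=O)C(OCc3ccccc3)C(C#C[Si](C)(C)C)Oc2c1OC
F4 | step 10 | 3-(benzyloxy)-2-[3,4-bis(benzyloxy)phenyl]-5-hydroxy-7,8-dimethoxy-4H-chromen-4-one | COc1cc(O)c2c(=O)c(OCc3ccccc3)c(-c3ccc(OCc4ccccc4)c(OCc4ccccc4)c3)oc2c1OC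
A1 | alternative 1 | racemic trans-2-[3,4-bis(benzyloxy)phenyl]-3-hydroxy-5,7,8-trimethoxychroman-4-one (one enantiomer drawn) | C(c1ccccc1)Oc1ccc(cc1OCc1ccccc1)[C@@H]1[C@H](C(=O)c2c(OC)cc(OC)c(OC)c2O1)O
A2 | alternative 1 | racemic 2-{1-[3,4-bis(benzyloxy)phenyl]-2-oxoethoxy}-3,4,6-trimethoxybenzaldehyde | O=CC(Oc1c(OC)c(OC)cc(OC)c1C=O)c1ccc(OCc2ccccc2)c(OCc2ccccc2)c1
A3 | alternative 2 | 2-[3,4-bis(benzyloxy)phenyl]-5,7,8-trimethoxy-4H-chromen-4-one | COc1cc(OC)c2c(=O)cc(-c3ccc(OCc4ccccc4)c(OCc4ccccc4)c3)oc2c1OC
A4 | alternative 2 | (Z)-3-[3,4-bis(benzyloxy)phenyl]-3-(2,3,5-trimethoxyphenoxy)prop-2-enoic acid | OC(=O)/C=C(\Oc1cc(OC)cc(OC)c1OC)c1ccc(OCc2ccccc2)c(OCc2ccccc2)c1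
A5 | alternative 3 | 3-(benzyloxy)-2-[3,4-bis(benzyloxy)phenyl]-5,8-dihydroxy-7-methoxy-4H-chromen-4-one (identical with 19) | COc1cc(O)c2c(=O)c(OCc3ccccc3)c(-c3ccc(OCc4ccccc4)c(OCc4ccccc4)c3)oc2c1O
A6 | alternative 3 | racemic 4-{5-(benzyloxy)-6-[3,4-bis(benzyloxy)phenyl]-4-oxo-4H-pyran-2-yl}-4-hydroxy-3-methoxycyclobut-2-en-1-one | COC1=CC(=O)C1(O)c1cc(=O)c(OCc2ccccc2)c(-c2ccc(OCc3ccccc3)c(OCc3ccccc3)c2)o1
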